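West and south-east are the runs to read; the flasks delta to eta repeat them at other charges of substrate and ask for target after 4.0 h.

| setting | west | south-east | delta | gamma | beta | alpha | eta |
|---|---|---|---|---|---|---|---|
| substrate | 0.41 M | 0.91 M | 0.40 M | 1.2 M | 0.80 M | 0.20 M | 0.12 M |
| gas phase | 21 mM (held) | 21 mM (held) | 21 mM (held) | 21 mM (held) | 21 mM (held) | 21 mM (held) | 21 mM (held) |
| remark | run made earlier | run made earlier |  |  |  |  |  |
| time |  |  | 4.0 h | 4.0 h | 4.0 h | 4.0 h | 4.0 h |

- west (time / h: target / %): 0.500: 55.3; 1.00: 54.2; 1.50: 53.2; 2.50: 53.6; 3.00: 54.1
- south-east (time / h: target / %): 0.250: 42.8; 0.417: 44.1; 0.833: 44.0; 1.33: 42.4; 3.00: 43.8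

(readings scatter by 1 percentage point)

- ranking by amount of target, in percent of the substrate charged, from high to low, at 4.0 h (delta / gamma / beta / alpha / eta)
- the amount of target, in percent of the substrate charged of the flask you put first, at 4.0 h
- the amount of target, in percent of the substrate charged of the flask you put last, at 4.0 h

- at the start none of the gas phase is in solution
- a reading or a percentage of target counts all its forms, free or not

Read down the target columns, west stays near a mean of 54.1% from 0.500 h to 3.00 h, and south-east near 43.4% from 0.250 h to 3.00 h. The asked time is later than both last readings, so this reckoning places each flask on its plateau and treats that plateau as a finished split of the charge.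

Read across, the larger charge gives less target. The reckoning assumes that the remainder is side product, formed from substrate without gas. Each plateau then becomes w, the side product per target and the inverse of a selectivity factor: 0.849 in west, and higher in south-east at 1.30.

Dissolved gas starts at zero and is fed from the gas phase. If it stands in a quasi-steady state, with feed balancing use, [dissolved gas] falls as [substrate] rises, and w climbs roughly on a straight line in the charge. The two runs give that line. Its slope is the gas penalty g, the rise of w per unit of charge, at 0.908 M⁻¹, and its value at zero charge is 0.477.

Target is then the share 1/(1+w), which falls along the charges: eta, alpha, delta, beta, gamma. Eta comes to 63.1% and gamma to 39.0%. Eta is charged with less than west and gamma with more than south-east, so both numbers are extrapolations.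

The forecast gives eta > alpha > delta > beta > gamma, with 73% and 39.5%, on the ground that “Target scales roughly as the square root of free substrate”; its order is the one above, and its top value stands higher than this reckoning's.

The flask gives eta > alpha > delta > beta > gamma, with 63.4% in eta and 40.0% in gamma. Gamma holds 12.5% as crystals, counted in its target, and the saturation of target makes no difference to gamma's target with all its forms counted. Delta is charged with less than west, so its number is an extrapolation too: the same g puts delta at 54.3%, and the flask gives 54.5%.

    substrate → side product (k = 0.108 min⁻¹)
    crystals ⇌ target, rate k2*(cs2 - [target]) while solid is left; crystals form when [target] > cs2 (solubility = 0.330 M, k = 0.398 min⁻¹)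
    gas phase ⇌ dissolved gas, rate k3*(csat - [dissolved gas]) (kL = 2.41 min⁻¹)
    substrate + dissolved gas → target (k = 12.7 M⁻¹ min⁻¹)

For the flask like gamma but charged with 3.0 M, g gives w = 3.20, so 23.8% of target. The computed flask holds 26.6%, more than the line gives.

Readings and results come from a simulation for substances that don't exist; the scatter is artificial.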